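Follow one catalyst molecule through these flasks and count the rounds to target it gives before it dies.

    starting material + free catalyst ⇌ catalyst intermediate A (K1 = 63 M⁻¹, k1 = 4600 M⁻¹ h⁻¹, Ea1 = 41.0 kJ mol⁻¹, ΔH1 = −42.0 kJ mol⁻¹)
    reagent + catalyst intermediate B → free catalyst + second product (k2 = 1300 M⁻¹ h⁻¹, Ea2 = 40.0 kJ mol⁻¹)
    reagent + catalyst intermediate A → free catalyst + target (k3 = 1.2 × 10⁵ M⁻¹ h⁻¹, Ea3 = 56.0 kJ mol⁻¹)
    second substrate + free catalyst ⇌ catalyst intermediate B (K4 = 9.6 M⁻¹, k4 = 2500 M⁻¹ h⁻¹, Ea4 = 44.0 kJ mol⁻¹, ΔH4 = −33.0 kJ mol⁻¹)
    starting material + catalyst intermediate B → spent catalyst A (k5 = 23 M⁻¹ h⁻¹, Ea5 = 73.0 kJ mol⁻¹)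
    catalyst intermediate B → spent catalyst B (k6 = 0.72 h⁻¹, Ea6 = 91.0 kJ mol⁻¹)
    (constants at 40 °C)

| setting | south-east | north | south | north-east |
|---|---|---|---|---|
| starting material | 0.050 M | 0.050 M | 0.050 M | 0.050 M |
| second substrate | 0.0500 M | 0.0500 M | 0.0500 M | 0.0500 M |
| reagent | 0.0350 M (fed, over 4.0 h) | 0.0350 M (fed, over 4.0 h) | 0.0350 M | 0.0350 M |
| free catalyst | 95 µM | 95 µM | 95 µM | 95 µM |
| time | 20 h | 20 h | 20 h | 20 h |
| remark | the addition at 10 °C, then warmed to 40 °C; the feed brings no volume worth counting | all else is in the flask from the start; the feed brings no volume worth counting | everything together at the start | everything together at the start at 10 °C, warmed to 40 °C at 4.0 h |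
| temperature |  | 40 °C | 40 °C |  |

- at 40 °C the constants are as listed, elsewhere as the activation energies and enthalpies make them

1. the flask that comes out highest in amount of target, in percent of the starting material charged, or "all alike" when all lie within 1.5 percentage points (south-east / north / south / north-east / all alike)
2. target at the end, in percent of the starting material charged, south-east
3. target at the end, in percent of the starting material charged, north
4. target at the end, in percent of the starting material charged, south
5. target at the end, in percent of the starting material charged, north-east

1. Turn the question round. For the reagent to run out before the catalyst dies in south, each catalyst has to make 368 rounds, which is the reagent charge over the catalyst charge. Reagent is the limiting reagent, since its charge is less than that of the starting material, and it allows 70.0 % target.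

2. Take the first fork in south, as charged. Intermediate A goes on with reagent at 4200 h⁻¹ and falls back at 73.0 h⁻¹, so it reaches target with a chance of 98.3 %.

3. Take the second fork in south. Intermediate B falls back at 260 h⁻¹, meets reagent at 45.5 h⁻¹ and dies at 1.87 h⁻¹, so each visit kills with a chance of 0.608 %.

4. Free catalyst enters intermediate A at 230 h⁻¹ and intermediate B at 125 h⁻¹. The turnover budget, the rounds to target per catalyst death, is therefore 298 in south, as charged.

5. That budget is less than the 368 rounds required, so in south the catalyst should die first. The budget allows about 56.6 % target at charged concentrations, and my reckoning expects somewhat less as those concentrations fall.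

6. In north the feed brings 0.00875 M h⁻¹, less than the 0.0218 M h⁻¹ that the charged catalyst can take up. [reagent] should stay low, the first chance should shrink, and by my reckoning north should lose target against south.

7. The budget uses the constants at 40 °C, so my reckoning stops short of ranking the flasks that start at 10 °C.

The forecast gives south-east 52 %, north 44 %, south 49 % and north-east 54 %, and says “the cold start gives the best result”.

The flasks give south-east 49.1 %, north 40.0 %, south 47.2 % and north-east 51.3 %, so north-east stands highest. North-east still holds 20 % of its reagent at 20.0 h, and its target reads 51.4 % at 200 h. South's target comes to 248 rounds per catalyst, less than the budget of 298.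

For the neighbour of north-east with 1.6 × 10⁻⁴ M of catalyst, the budget gives 0.0476 M of rounds, more than the 0.0350 M of reagent, so reagent should run out first. It does: reagent stands at 0 % at 20.0 h, with target at 63.8 % and second product at 0.00309 M.

(The rate constants stand for no real mixture; the result is computed.)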